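**Retrosynthetic overview**
1. The target comes from acid cleavage of the two MOM ethers on ring B of a 7-hydroxyisoflavan. Ring C (the dihydropyran) is the only ring built, closed in the last-but-one step by intramolecular Mitsunobu etherification (O1–C2).
2. The C4–C4a bond comes from a Negishi sp3–sp2 coupling: a primary alkylzinc carrying C2, C3, C4 and ring B, with a ring A aryl bromide whose two oxygens are masked as diethylcarbamates (cleaved later by LiAlH4, leaving MOM intact).
3. The C3 stereocentre comes from lipase-catalysed desymmetrisation of a prochiral 2-aryl-propane-1,3-diol. An acetate-to-silyl swap makes the enzyme-marked arm C4 and the other arm C2.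
4. The diol comes from Pd-catalysed arylation of diethyl malonate and LiAlH4 reduction. Both prenylated aryl bromides come from 4-bromoresorcinol by lithiation between the two oxygens and copper-mediated prenylation.
5. Ring order: rings A and B are bought (4-bromoresorcinol, used twice); ring C is formed in step 14.

Abbreviations: ArB = 2,4-bis(methoxymethoxy)-3-(3-methylbut-2-en-1-yl)phenyl; prenyl = 3-methylbut-2-en-1-yl; MOM = methoxymethyl; TBDPS = tert-butyldiphenylsilyl.

Assumption: in the acylation mode the lipase marks the hydroxymethyl group that gives the (S)-monoacetate drawn below; this sense is not known for this substrate and must be checked on the first run (Mosher ester), and the fallback for that step covers the opposite outcome.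

**Route**

Step 1
Reactants: 1 4-bromoresorcinol
Product: 2 1-bromo-2,4-bis(methoxymethoxy)benzene
Conditions: MOMCl, i-Pr2NEt, CH2Cl2, 0 °C → rt
Reagents that add atoms: chloromethyl methyl ether (MOMCl), COCCl
Why: Double O-alkylation (Williamson-type acetal formation) installs two MOM groups that later direct metalation and survive base, hydride, Pd and Zn.

Step 2
Reactants: 2 1-bromo-2,4-bis(methoxymethoxy)benzene; 3 prenyl bromide
Product: 6 1-bromo-2,4-bis(methoxymethoxy)-3-prenylbenzene, via aryllithium 4 (not isolated), via arylcopper 5 (not isolated)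
Conditions: lithium 2,2,6,6-tetramethylpiperidide (from TMPH, n-BuLi), THF, −78 °C; CuBr·SMe2; then 3, −78 → 0 °C
Reagents that add atoms: none
Why: Directed ortho-metalation by the amide base removes the most acidic proton (between the two MOM-oxy groups) without bromine–lithium exchange, and the arylcopper is allylated at the unhindered CH2 end of prenyl bromide (SN2) to give the linear prenyl group.

Step 3
Reactants: 6 1-bromo-2,4-bis(methoxymethoxy)-3-prenylbenzene; 7 diethyl malonate
Product: 8 diethyl 2-(ArB)malonate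
Conditions: Pd(OAc)2 (2 mol%), P(t-Bu)3·HBF4 (4 mol%), K3PO4, toluene, 80 °C
Reagents that add atoms: none
Why: Pd-catalysed α-arylation of a malonate (Buchwald–Hartwig-type C–C coupling) works on electron-rich, ortho-substituted aryl bromides with a bulky trialkylphosphine, and the trisubstituted prenyl alkene is inert.

Step 4
Reactants: 8 diethyl 2-(ArB)malonate
Product: 9 2-(ArB)propane-1,3-diol (prochiral)
Conditions: LiAlH4, THF, 0 °C → rt (malonate added to the hydride)
Reagents that add atoms: none
Why: Hydride reduction of both esters gives the 1,3-diol; inverse addition keeps reduction ahead of enolisation of the acidic aryl malonate, and MOM ethers and the alkene are untouched.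

Step 5
Reactants: 9 2-(ArB)propane-1,3-diol
Product: 10 (2S)-2-(ArB)-3-hydroxypropyl acetate
Conditions: lipase (immobilised Burkholderia cepacia lipase), vinyl acetate, MTBE, 25 °C
Reagents that add atoms: vinyl acetate, C=COC(C)=O
Why: Lipase-catalysed irreversible transesterification acetylates one of the two enantiotopic CH2OH groups (enzymatic desymmetrisation), which creates the C3 stereocentre; slight over-acylation to the achiral diacetate removes the minor enantiomer and raises the ee.

Step 6
Reactants: 10 (2S)-2-(ArB)-3-hydroxypropyl acetate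
Product: 11 (2R)-2-(ArB)-3-[(tert-butyldiphenylsilyl)oxy]propyl acetate
Conditions: TBDPSCl, imidazole, CH2Cl2, 0 °C → rt
Reagents that add atoms: tert-butyl(chloro)diphenylsilane (TBDPSCl), CC(C)(C)[Si](Cl)(c1ccccc1)c1ccccc1
Why: Immediate silylation of the free primary alcohol stops 1,3-acyl migration (the racemisation path of such monoacetates) and locks this arm as the future C2–O; the descriptor changes only through CIP priorities.

Step 7
Reactants: 11 (2R)-2-(ArB)-3-[(tert-butyldiphenylsilyl)oxy]propyl acetate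
Product: 12 (2R)-2-(ArB)-3-[(tert-butyldiphenylsilyl)oxy]propan-1-ol
Conditions: K2CO3 (0.2 equiv), MeOH, 0 °C
Reagents that add atoms: none
Why: Base-catalysed methanolysis (transesterification) frees the enzyme-marked arm, and the bulky TBDPS ether neither cleaves nor migrates under these conditions.

Step 8
Reactants: 12 (2R)-2-(ArB)-3-[(tert-butyldiphenylsilyl)oxy]propan-1-ol
Product: 13 tert-butyl{[(2S)-2-(ArB)-3-iodopropyl]oxy}diphenylsilane
Conditions: I2, PPh3, imidazole, CH2Cl2, 0 °C → rt
Reagents that add atoms: iodine, II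
Why: Appel-type iodination converts the primary alcohol to the iodide by SN2 at CH2 under near-neutral, cold conditions, so the adjacent stereocentre is untouched and iodide stays ahead of participation by the ortho MOM oxygen.

Step 9
Reactants: 1 4-bromoresorcinol
Product: 14 4-bromo-1,3-phenylene bis(N,N-diethylcarbamate)
Conditions: Et2NCOCl, K2CO3, MeCN, reflux
Reagents that add atoms: N,N-diethylcarbamoyl chloride, CCN(CC)C(Cl)=O
Why: O-carbamoylation gives two strong ortho-directing groups that are stable to acid-free Pd/Zn chemistry and are later removed by hydride without touching the MOM ethers of ring B.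

Step 10
Reactants: 14 4-bromo-1,3-phenylene bis(N,N-diethylcarbamate); 3 prenyl bromide
Product: 17 4-bromo-2-prenyl-1,3-phenylene bis(N,N-diethylcarbamate), via aryllithium 15 (not isolated), via arylcopper 16 (not isolated)
Conditions: lithium 2,2,6,6-tetramethylpiperidide (from TMPH, n-BuLi), THF, −78 °C; CuBr·SMe2, −78 °C; then 3, −78 → 0 °C
Reagents that add atoms: none
Why: Directed ortho-metalation between the two carbamates, then transmetalation to copper at −78 °C before warming, avoids the anionic ortho-Fries rearrangement and gives clean SN2 allylation to the future C8 prenyl group.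

Step 11
Reactants: 13 tert-butyl{[(2S)-2-(ArB)-3-iodopropyl]oxy}diphenylsilane; 17 4-bromo-2-prenyl-1,3-phenylene bis(N,N-diethylcarbamate)
Product: 19 4-{(2S)-2-(ArB)-3-[(tert-butyldiphenylsilyl)oxy]propyl}-2-prenyl-1,3-phenylene bis(N,N-diethylcarbamate), via alkylzinc iodide 18 (not isolated)
Conditions: Zn dust (I2-activated), DMA, 40 °C; then 17, Pd2(dba)3 (2.5 mol%), SPhos (10 mol%), 50 °C
Reagents that add atoms: none
Why: Zinc insertion into the primary iodide and Negishi sp3–sp2 coupling (oxidative addition of the aryl bromide to zerovalent palladium, fast reductive elimination with SPhos) forms C4–C4a at a CH2 carbon, so C3 is not touched and β-hydride elimination is suppressed.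

Step 12
Reactants: 19 the coupled bis-carbamate
Product: 20 4-{(2S)-2-(ArB)-3-[(tert-butyldiphenylsilyl)oxy]propyl}-2-prenylbenzene-1,3-diol
Conditions: LiAlH4, THF, reflux
Reagents that add atoms: none
Why: Hydride attack at the carbamate carbonyl expels the aryloxide (reductive carbamate cleavage) and frees only the ring A phenols, while MOM ethers, the silyl ether and the alkenes are inert.

Step 13
Reactants: 20 the silyl-protected ring A resorcinol
Product: 21 4-[(2S)-2-(ArB)-3-hydroxypropyl]-2-prenylbenzene-1,3-diol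
Conditions: TBAF, THF, 0 °C → rt
Reagents that add atoms: none
Why: Fluoride-driven desilylation (strong Si–F bond) unmasks the primary alcohol under non-acidic conditions that spare MOM and prenyl groups.

Step 14
Reactants: 21 4-[(2S)-2-(ArB)-3-hydroxypropyl]-2-prenylbenzene-1,3-diol
Product: 22 (3S)-3-(ArB)-8-prenyl-3,4-dihydro-2H-chromen-7-ol
Conditions: PPh3, DIAD, THF (0.005 M), 0 °C → rt
Reagents that add atoms: none
Why: Intramolecular Mitsunobu etherification closes ring C, since only the phenol ortho to the side chain can reach the activated primary carbon (6-exo-tet) and high dilution keeps the distal 7-OH from intermolecular alkylation; the reaction is at CH2, so C3 stays (S).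

Step 15
Reactants: 22 (3S)-3-(ArB)-8-prenyl-3,4-dihydro-2H-chromen-7-ol
Product: 23 (3S)-7,2',4'-trihydroxy-8,3'-diprenylisoflavan (target)
Conditions: HCl (1.25 M in MeOH), MeOH, rt
Reagents that add atoms: none
Why: Acid-catalysed acetal cleavage (transacetalisation to dimethoxymethane) removes both aryl MOM ethers at room temperature, mild enough to avoid cyclisation of the prenyl groups onto the neighbouring phenols, and the C3 stereocentre is not acidic.

**Compound list**
1 | 4-bromoresorcinol (4-bromobenzene-1,3-diol) | Oc1ccc(Br)c(O)c1 | starting material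
2 | 1-bromo-2,4-bis(methoxymethoxy)benzene | COCOc1ccc(Br)c(OCOC)c1 | intermediate
3 | prenyl bromide (1-bromo-3-methylbut-2-ene) | CC(C)=CCBr | starting material
4 | [3-bromo-2,6-bis(methoxymethoxy)phenyl]lithium | COCOc1ccc(Br)c(OCOC)c1[Li] | intermediate
5 | [3-bromo-2,6-bis(methoxymethoxy)phenyl]copper | COCOc1ccc(Br)c(OCOC)c1[Cu] | intermediate
6 | 1-bromo-2,4-bis(methoxymethoxy)-3-(3-methylbut-2-en-1-yl)benzene | COCOc1ccc(Br)c(OCOC)c1CC=C(C)C | intermediate
7 | diethyl malonate | CCOC(=O)CC(=O)OCC | starting material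
8 | diethyl 2-[2,4-bis(methoxymethoxy)-3-(3-methylbut-2-en-1-yl)phenyl]malonate | CCOC(=O)C(C(=O)OCC)c1ccc(OCOC)c(CC=C(C)C)c1OCOC | intermediate
9 | 2-[2,4-bis(methoxymethoxy)-3-(3-methylbut-2-en-1-yl)phenyl]propane-1,3-diol | OCC(CO)c1ccc(OCOC)c(CC=C(C)C)c1OCOC | intermediate
10 | (2S)-2-(ArB)-3-hydroxypropyl acetate | COCOc1ccc([C@H](COC(C)=O)CO)c(OCOC)c1CC=C(C)C | intermediate
11 | (2R)-2-(ArB)-3-[(tert-butyldiphenylsilyl)oxy]propyl acetate | COCOc1ccc([C@H](COC(C)=O)CO[Si](c2ccccc2)(c2ccccc2)C(C)(C)C)c(OCOC)c1CC=C(C)C | intermediate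
12 | (2R)-2-(ArB)-3-[(tert-butyldiphenylsilyl)oxy]propan-1-ol | COCOc1ccc([C@H](CO)CO[Si](c2ccccc2)(c2ccccc2)C(C)(C)C)c(OCOC)c1CC=C(C)C | intermediate
13 | tert-butyl{[(2S)-2-(ArB)-3-iodopropyl]oxy}diphenylsilane | COCOc1ccc([C@H](CI)CO[Si](c2ccccc2)(c2ccccc2)C(C)(C)C)c(OCOC)c1CC=C(C)C | intermediate
14 | 4-bromo-1,3-phenylene bis(N,N-diethylcarbamate) | CCN(CC)C(=O)Oc1ccc(Br)c(OC(=O)N(CC)CC)c1 | intermediate
15 | [3-bromo-2,6-bis(diethylcarbamoyloxy)phenyl]lithium | CCN(CC)C(=O)Oc1ccc(Br)c(OC(=O)N(CC)CC)c1[Li] | intermediate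
16 | [3-bromo-2,6-bis(diethylcarbamoyloxy)phenyl]copper | CCN(CC)C(=O)Oc1ccc(Br)c(OC(=O)N(CC)CC)c1[Cu] | intermediate
17 | 4-bromo-2-(3-methylbut-2-en-1-yl)-1,3-phenylene bis(N,N-diethylcarbamate) | CCN(CC)C(=O)Oc1ccc(Br)c(OC(=O)N(CC)CC)c1CC=C(C)C | intermediate
18 | {(2S)-2-(ArB)-3-[(tert-butyldiphenylsilyl)oxy]propyl}zinc iodide | COCOc1ccc([C@H](C[Zn]I)CO[Si](c2ccccc2)(c2ccccc2)C(C)(C)C)c(OCOC)c1CC=C(C)C | intermediate
19 | 4-{(2S)-2-(ArB)-3-[(tert-butyldiphenylsilyl)oxy]propyl}-2-(3-methylbut-2-en-1-yl)-1,3-phenylene bis(N,N-diethylcarbamate) | COCOc1ccc([C@H](Cc2ccc(OC(=O)N(CC)CC)c(CC=C(C)C)c2OC(=O)N(CC)CC)CO[Si](c3ccccc3)(c3ccccc3)C(C)(C)C)c(OCOC)c1CC=C(C)C | intermediate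
20 | 4-{(2S)-2-(ArB)-3-[(tert-butyldiphenylsilyl)oxy]propyl}-2-(3-methylbut-2-en-1-yl)benzene-1,3-diol | COCOc1ccc([C@H](Cc2ccc(O)c(CC=C(C)C)c2O)CO[Si](c3ccccc3)(c3ccccc3)C(C)(C)C)c(OCOC)c1CC=C(C)C | intermediate
21 | 4-[(2S)-2-(ArB)-3-hydroxypropyl]-2-(3-methylbut-2-en-1-yl)benzene-1,3-diol | COCOc1ccc([C@H](Cc2ccc(O)c(CC=C(C)C)c2O)CO)c(OCOC)c1CC=C(C)C | intermediate
22 | (3S)-3-[2,4-bis(methoxymethoxy)-3-(3-methylbut-2-en-1-yl)phenyl]-8-(3-methylbut-2-en-1-yl)-3,4-dihydro-2H-chromen-7-ol | COCOc1ccc([C@H]2COc3c(ccc(O)c3CC=C(C)C)C2)c(OCOC)c1CC=C(C)C | intermediate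
23 | 4-[(3S)-7-hydroxy-8-(3-methylbut-2-en-1-yl)-3,4-dihydro-2H-chromen-3-yl]-2-(3-methylbut-2-en-1-yl)benzene-1,3-diol | CC(C)=CCc1c(O)ccc([C@H]2COc3c(ccc(O)c3CC=C(C)C)C2)c1O | target

**Totals**
Total step count: 15. Longest linear sequence: 13 steps (steps 1–8, then 11–15, from 4-bromoresorcinol); the ring A branch is steps 9–10.

**Three steps most likely to fail, with fallbacks**

Step 5 (lipase desymmetrisation; ee and sense are uncertain with the crowded 2,3,4-trisubstituted aryl group). The fallback sets out from 9 and comes back at 21. It uses the enzyme in the hydrolytic mode and lets the freed arm, not the acetylated one, become C4. Acetylation of 9 (Ac2O, pyridine) gives the prochiral diacetate F1. Lipase hydrolysis in pH 7 phosphate buffer/MTBE removes the acetate from the arm the enzyme would otherwise acylate and gives the (R)-monoacetate F2. Direct Appel iodination (I2, PPh3, imidazole, 0 °C) gives the iodo acetate F3. Zinc insertion gives the alkylzinc iodide F4, and Negishi coupling with 17 (Pd2(dba)3, SPhos) gives the coupled acetate F5. LiAlH4 in refluxing THF then cleaves the acetate and both carbamates in one operation to give 21. If the acylation run of step 5 itself delivers F2 instead of 10, that material enters this sequence at F2, so either sense of enzyme selectivity leads to the (S) target.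

Step 11 (Negishi coupling; risks are slow zinc insertion, β-hydride elimination and the ortho-carbamate on the bromide). The fallback sets out from 13 and comes back at 19 by a B-alkyl Suzuki–Miyaura coupling. Iodine–lithium exchange on 13 (t-BuLi, 2 equiv, Et2O, −78 °C) gives the primary alkyllithium F6. Trapping with B-methoxy-9-BBN gives the lithium B-alkyl-B-methoxy-9-BBN borate F7. This is coupled with 17 (PdCl2(dppf), aqueous K3PO4, DMF, rt) to give 19.

Step 15 (MOM removal by Brønsted acid with two prenyl groups ortho to phenols; the risk is cyclisation to dimethylchromans or addition of MeOH/HCl to the alkenes). The fallback sets out from 22 and comes back at 23 without protic acid. TMSOTf with 2,2'-bipyridyl (CH2Cl2, 0 °C) exchanges both aryl MOM ethers for silyl ethers and silylates the 7-OH, giving the tris(trimethylsilyl) ether F8. K2CO3 in MeOH at 0 °C then frees 23.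

**Further compounds**
F1 | step 5 | 2-(ArB)propane-1,3-diyl diacetate | CC(=O)OCC(COC(C)=O)c1ccc(OCOC)c(CC=C(C)C)c1OCOC
F2 | step 5 | (2R)-2-(ArB)-3-hydroxypropyl acetate | COCOc1ccc([C@H](CO)COC(C)=O)c(OCOC)c1CC=C(C)C
F3 | step 5 | (2S)-2-(ArB)-3-iodopropyl acetate | COCOc1ccc([C@H](CI)COC(C)=O)c(OCOC)c1CC=C(C)C
F4 | step 5 | [(2S)-3-acetoxy-2-(ArB)propyl]zinc iodide | COCOc1ccc([C@H](C[Zn]I)COC(C)=O)c(OCOC)c1CC=C(C)C
F5 | step 5 | (2S)-2-(ArB)-3-[2,4-bis(diethylcarbamoyloxy)-3-(3-methylbut-2-en-1-yl)phenyl]propyl acetate | COCOc1ccc([C@H](Cc2ccc(OC(=O)N(CC)CC)c(CC=C(C)C)c2OC(=O)N(CC)CC)COC(C)=O)c(OCOC)c1CC=C(C)C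
F6 | step 11 | {(2S)-2-(ArB)-3-[(tert-butyldiphenylsilyl)oxy]propyl}lithium | COCOc1ccc([C@H](C[Li])CO[Si](c2ccccc2)(c2ccccc2)C(C)(C)C)c(OCOC)c1CC=C(C)C
F7 | step 11 | lithium {(2S)-2-(ArB)-3-[(tert-butyldiphenylsilyl)oxy]propyl}(methoxy)-9-borabicyclo[3.3.1]nonan-9-uide | COCOc1ccc([C@H](C[B-]2(OC)C3CCCC2CCC3)CO[Si](c4ccccc4)(c4ccccc4)C(C)(C)C)c(OCOC)c1CC=C(C)C.[Li+]
F8 | step 15 | (3S)-7-(trimethylsilyloxy)-3-[2,4-bis(trimethylsilyloxy)-3-(3-methylbut-2-en-1-yl)phenyl]-8-(3-methylbut-2-en-1-yl)-3,4-dihydro-2H-chromene | C[Si](C)(C)Oc1ccc([C@H]2COc3c(ccc(O[Si](C)(C)C)c3CC=C(C)C)C2)c(O[Si](C)(C)C)c1CC=C(C)C
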